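**Assumption:** the SMILES fixes only the three sp3 centres (1R,3R in the tetrahydro half, 3R in the dihydro half). The two outer C5–C8′ axes are not encoded and the central axis is configurationally labile. Each monomer is therefore carried on as one chromatographically separated atropo-diastereomer, and SMILES are written without axial descriptors.

## Retrosynthetic overview
1. Target ⇒ tri-O-benzyl dimer ⇒ the central naphthalene–naphthalene bond (C6′–C6″), made last by anodic dehydrogenative coupling inside an unsymmetrical diisopropylsilylene bis(naphthyl ether) that pairs the two different halves.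
2. Each half ⇒ Suzuki coupling (C5–C8′) of one common naphthalene boronate with a 5-bromoisoquinoline.
3. Both bromoisoquinolines ⇒ one common 5-bromo-6,8-bis(benzyloxy)-3,4-dihydroisoquinoline (Bischler–Napieralski ring closure). Trans-selective hydride reduction gives the right half. Chelation-controlled 8-O-debenzylation followed by O-methylation gives the left half.
4. Both C3 centres ⇒ one D-alaninol-derived cyclic sulfamidate opened by an aryl Grignard. C1 is set by 1,3-induction from C3.
5. Naphthalene ⇒ vinylketene acetal plus chlorobenzoquinone Diels–Alder. Ring order: the N-heterocycle and the naphthalene are built in parallel, then the two outer biaryl bonds, then the central biaryl bond.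

## Route

**Step 1**
Reactants: 1 (1,3-bis(benzyloxy)-5-bromobenzene); 2 (tert-butyl (4R)-4-methyl-1,2,3-oxathiazolidine-3-carboxylate 2,2-dioxide)
Product: 3, tert-butyl N-[(2R)-1-[3,5-bis(benzyloxy)phenyl]propan-2-yl]carbamate
Conditions: 1, Mg, THF, 50 °C; CuI (10 mol %), 2, −30 °C → rt; 1 M HCl, rt
Reagents that add atoms: none
Why: Cu-catalysed SN2 opening of the cyclic sulfamidate by the aryl Grignard occurs at the primary CH2–O carbon, so the purchased (R) centre is untouched and becomes C3 of both halves.

**Step 2**
Reactants: 3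
Product: 4, N-[(2R)-1-[3,5-bis(benzyloxy)phenyl]propan-2-yl]acetamide
Conditions: 4 M HCl/dioxane, rt; concentrate; Ac2O, Et3N, CH2Cl2, 0 °C → rt
Reagents that add atoms: acetic anhydride, CC(=O)OC(C)=O
Why: Boc acidolysis followed by N-acetylation in one flask; aryl benzyl ethers tolerate anhydrous HCl at rt.

**Step 3**
Reactants: 4
Product: 5, N-[(2R)-1-[3,5-bis(benzyloxy)-2-bromophenyl]propan-2-yl]acetamide
Conditions: NBS (1.0 equiv), MeCN, −20 → 0 °C, dark
Reagents that add atoms: N-bromosuccinimide, O=C1CCC(=O)N1Br
Why: Electrophilic bromination of a 3,5-dialkoxyalkylbenzene goes para to one OR and ortho to the chain (two equivalent sites) rather than between the two OR groups, and doing it before ring closure avoids bromination of an enamine tautomer.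

**Step 4**
Reactants: 5
Product: 6, (3R)-6,8-bis(benzyloxy)-5-bromo-1,3-dimethyl-3,4-dihydroisoquinoline
Conditions: Tf2O, 2-chloropyridine, CH2Cl2, −78 → 23 °C
Reagents that add atoms: none
Why: Bischler–Napieralski cyclisation of the nitrilium ion onto the only free ortho carbon (para and ortho to OBn), under buffered conditions that spare the benzyl ethers and C3.

**Step 5**
Reactants: 6
Product: 7, (1R,3R)-6,8-bis(benzyloxy)-5-bromo-1,3-dimethyl-1,2,3,4-tetrahydroisoquinoline (trans)
Conditions: AlMe3, LiAlH4, THF, −78 → −20 °C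
Reagents that add atoms: none
Why: In this Lewis-acid-modified hydride reduction under 1,3-induction, AlMe3 on nitrogen shields the normally preferred face, so hydride enters syn to the C3-methyl and C1-Me ends up anti to it (1R, trans, about 9:1, cis isomer removed on silica); ArBr survives at or below −20 °C.

**Step 6**
Reactants: 6
Product: 8, (3R)-6-(benzyloxy)-5-bromo-1,3-dimethyl-3,4-dihydroisoquinolin-8-ol
Conditions: BCl3 (1.1 equiv), CH2Cl2, −78 → −30 °C; MeOH, aq NaHCO3
Reagents that add atoms: none
Why: In this chelation-controlled ether cleavage (as for o-alkoxyaryl ketones), boron bridges the imine N and the peri 8-oxygen in a six-membered chelate, so only that benzyl group is lost and the remote 6-OBn stays.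

**Step 7**
Reactants: 8
Product: 9, (3R)-6-(benzyloxy)-5-bromo-8-methoxy-1,3-dimethyl-3,4-dihydroisoquinoline
Conditions: MeOH, PPh3, DIAD, THF, 0 °C → rt
Reagents that add atoms: methanol, CO
Why: Mitsunobu etherification O-methylates the acidic, N-hydrogen-bonded phenol under neutral conditions and avoids the imine N-quaternisation that MeI could cause.

**Step 8**
Reactants: 10 (methyl 3-methylbut-2-enoate)
Product: 11, (1-methoxy-3-methylbuta-1,3-dien-1-yl)oxytrimethylsilane
Conditions: LDA, THF, −78 °C; TMSCl
Reagents that add atoms: chlorotrimethylsilane, C[Si](C)(C)Cl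
Why: Kinetic γ-deprotonation to the extended dienolate and O-silylation gives the vinylketene silyl acetal.

**Step 9**
Reactants: 11; 12 (2-chloro-1,4-benzoquinone)
Product: 13, 5-hydroxy-7-methyl-1,4-naphthoquinone (7-methyljuglone)
Conditions: CH2Cl2, −20 °C → rt; 1 M HCl/THF
Reagents that add atoms: none
Why: Brassard-type Diels–Alder reaction followed by loss of HCl and MeOH aromatises without an oxidant, and the diene substitution places O at C5 and CH3 at C7.

**Step 10**
Reactants: 13
Product: 14, 5-methoxy-7-methyl-1,4-naphthoquinone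
Conditions: MeI, Ag2O, CH2Cl2, rt
Reagents that add atoms: iodomethane, CI
Why: Ag2O-promoted O-methylation is the standard way to etherify the chelated peri-OH of juglones.

**Step 11**
Reactants: 14
Product: 15, 5-methoxy-7-methylnaphthalene-1,4-diol
Conditions: Na2S2O4, EtOAc/H2O, rt, Ar (used directly)
Reagents that add atoms: none
Why: Dithionite reduces the quinone to the hydroquinone.

**Step 12**
Reactants: 15
Product: 16, 5-methoxy-7-methyl-4-(triisopropylsilyloxy)naphthalen-1-yl trifluoromethanesulfonate
Conditions: Tf2O (1.0 equiv), 2,6-lutidine, CH2Cl2, −78 °C; then TIPSOTf, −78 °C → rt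
Reagents that add atoms: triflic anhydride, O=S(=O)(OS(=O)(=O)C(F)(F)F)C(F)(F)F; TIPSOTf, CC(C)[Si](OS(=O)(=O)C(F)(F)F)(C(C)C)C(C)C
Why: Regioselective sulfonylation occurs because the C4-OH is hydrogen-bonded to and crowded by the peri-OMe, so the free C1-OH is triflated first and the remaining OH is then silylated in the same pot.

**Step 13**
Reactants: 16
Product: 17, triisopropyl{[8-methoxy-6-methyl-4-(4,4,5,5-tetramethyl-1,3,2-dioxaborolan-2-yl)naphthalen-1-yl]oxy}silane
Conditions: B2pin2, PdCl2(dppf), KOAc, dioxane, 85 °C
Reagents that add atoms: bis(pinacolato)diboron, CC1(C)OB(OC1(C)C)B1OC(C)(C)C(C)(C)O1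
Why: Miyaura borylation of the aryl triflate; the TIPS ether prevents protodeboronation of a para-naphtholate boronate.

**Step 14**
Reactants: 9; 17
Product: 18, 4-[(3R)-6-(benzyloxy)-8-methoxy-1,3-dimethyl-3,4-dihydroisoquinolin-5-yl]-8-methoxy-6-methylnaphthalen-1-ol
Conditions: SPhos Pd G3 (5 mol %), K3PO4, toluene/H2O 10:1, 90 °C; then TBAF, THF, rt; separate atropisomers
Reagents that add atoms: none
Why: Suzuki–Miyaura coupling with a bulky biarylphosphine forms the hindered C5–C8′ bond, the cyclic ketimine is inert to phosphate, and fluoride frees the naphthol in the same pot.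

**Step 15**
Reactants: 7; 17
Product: 19, 4-[(1R,3R)-6,8-bis(benzyloxy)-1,3-dimethyl-1,2,3,4-tetrahydroisoquinolin-5-yl]-8-methoxy-6-methylnaphthalen-1-ol
Conditions: as Step 14; separate atropisomers
Reagents that add atoms: none
Why: This is the same Suzuki–Miyaura coupling and desilylation, and the doubly α-branched secondary amine is too hindered to undergo N-arylation.

**Step 16**
Reactants: 18; 19
Product: 20, diisopropylsilanediyl mixed bis(naphthyl ether) of 18 and 19 (18-O–Si(iPr)2–O-19)
Conditions: 18 added to iPr2SiCl2 (4 equiv), Et3N, CH2Cl2, 0 °C; excess silane removed in vacuo; 19, imidazole, DMAP, CH2Cl2, rt; aqueous wash (removes chloride), Et3N-deactivated SiO2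
Reagents that add atoms: dichlorodiisopropylsilane, CC(C)[Si](Cl)(Cl)C(C)C
Why: In stepwise silaketal formation the second substitution at the bulky iPr2Si centre is much slower than the first, so the monochlorosilane of 18 (which has no N–H) can be formed cleanly and then captured by the only free OH of 19.

**Step 17**
Reactants: 20
Product: 21, 6,6‴,8‴-tri-O-benzyl michellamine F (central binaphthol free)
Conditions: 20·2TfOH (2 mM), 2,6-di-tert-butylpyridine (2.5 equiv), Bu4NOTf (0.1 M), CH2Cl2/HFIP 9:1, divided cell, BDD anode/Pt cathode, 0 °C, 0.5 mA cm⁻², 2.1 F mol⁻¹; then Et3N·3HF, rt (bridged dioxasilepine not isolated); aq Na2S2O4/NaHCO3, Ar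
Reagents that add atoms: none
Why: Proposed new method: anodic intramolecular dehydrogenative aryl–aryl coupling of an unsymmetrical bis(naphthyloxy)silane. One-electron oxidation of either 1-silyloxy-8-methoxynaphthalene (about +1.2 V, well below the benzyloxy-arenes and the protonated N atoms) gives a radical cation with spin and charge at C2 and C4. C4 is blocked by the isoquinoline, and the tether holds C2 of the neutral partner in a seven-membered transition state, so attack followed by −H⁺/−e⁻/−H⁺ forms only the ortho,ortho′ hetero-dimer. O-silylation blocks C–O coupling and over-oxidation to the binaphthylidenedione, and the divided cell keeps the iminium away from the cathode. No stereo-element is fixed because the new axis is labile. The closest known reaction types are hypervalent-iodine or anodic coupling of tethered aryl ethers and anodic phenol–arene cross-coupling in HFIP.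

**Step 18**
Reactants: 21
Product: 22, michellamine F
Conditions: 21·2HCl, BCl3 (12 equiv), C6HMe5 (15 equiv), CH2Cl2, −78 °C, 45 min; MeOH/CHCl3 quench; RP-HPLC, neutralise
Reagents that add atoms: none
Why: BCl3 with pentamethylbenzene as cation scavenger removes the three aryl benzyl ethers at −78 °C, where aryl methyl ethers survive, the pre-protonated iminium cannot chelate boron to the 8-OMe, and no reducing agent touches C=N.

## Compound list
1 | 1,3-bis(benzyloxy)-5-bromobenzene | Brc1cc(OCc2ccccc2)cc(OCc2ccccc2)c1 | starting material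
2 | tert-butyl (4R)-4-methyl-1,2,3-oxathiazolidine-3-carboxylate 2,2-dioxide | C[C@@H]1COS(=O)(=O)N1C(=O)OC(C)(C)C | starting material (chiral pool)
3 | (R)-Boc-amine | CC(C)(C)OC(=O)N[C@H](C)Cc1cc(OCc2ccccc2)cc(OCc2ccccc2)c1 | intermediate
4 | (R)-acetamide | CC(=O)N[C@H](C)Cc1cc(OCc2ccccc2)cc(OCc2ccccc2)c1 | intermediate
5 | (R)-2-bromoaryl acetamide | CC(=O)N[C@H](C)Cc1cc(OCc2ccccc2)cc(OCc2ccccc2)c1Br | intermediate
6 | (3R)-6,8-bis(benzyloxy)-5-bromo-1,3-dimethyl-3,4-dihydroisoquinoline | CC1=N[C@H](C)Cc2c(Br)c(OCc3ccccc3)cc(OCc3ccccc3)c12 | intermediate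
7 | (1R,3R)-6,8-bis(benzyloxy)-5-bromo-1,3-dimethyl-1,2,3,4-tetrahydroisoquinoline | Brc1c(OCc2ccccc2)cc(OCc2ccccc2)c2c1C[C@@H](C)N[C@@H]2C | intermediate
8 | (3R)-6-(benzyloxy)-5-bromo-1,3-dimethyl-3,4-dihydroisoquinolin-8-ol | CC1=N[C@H](C)Cc2c(Br)c(OCc3ccccc3)cc(O)c12 | intermediate
9 | (3R)-6-(benzyloxy)-5-bromo-8-methoxy-1,3-dimethyl-3,4-dihydroisoquinoline | COc1cc(OCc2ccccc2)c(Br)c2c1C(C)=N[C@H](C)C2 | intermediate
10 | methyl 3-methylbut-2-enoate | COC(=O)C=C(C)C | starting material
11 | (1-methoxy-3-methylbuta-1,3-dien-1-yl)oxytrimethylsilane | COC(=CC(C)=C)O[Si](C)(C)C | intermediate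
12 | 2-chloro-1,4-benzoquinone | O=C1C=CC(=O)C(Cl)=C1 | starting material
13 | 5-hydroxy-7-methyl-1,4-naphthoquinone | Cc1cc(O)c2C(=O)C=CC(=O)c2c1 | intermediate
14 | 5-methoxy-7-methyl-1,4-naphthoquinone | COc1cc(C)cc2C(=O)C=CC(=O)c12 | intermediate
15 | 5-methoxy-7-methylnaphthalene-1,4-diol | COc1cc(C)cc2c(O)ccc(O)c12 | intermediate
16 | 5-methoxy-7-methyl-4-(TIPS-oxy)naphthalen-1-yl triflate | COc1cc(C)cc2c(OS(=O)(=O)C(F)(F)F)ccc(O[Si](C(C)C)(C(C)C)C(C)C)c12 | intermediate
17 | naphthyl pinacol boronate (4-OTIPS) | COc1cc(C)cc2c(B3OC(C)(C)C(C)(C)O3)ccc(O[Si](C(C)C)(C(C)C)C(C)C)c12 | intermediate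
18 | left (dihydroisoquinoline) monomer naphthol | COc1cc(OCc2ccccc2)c(-c2ccc(O)c3c(OC)cc(C)cc23)c2c1C(C)=N[C@H](C)C2 | intermediate
19 | right (trans-tetrahydroisoquinoline) monomer naphthol | COc1cc(C)cc2c(-c3c(OCc4ccccc4)cc(OCc4ccccc4)c4c3C[C@@H](C)N[C@@H]4C)ccc(O)c12 | intermediate
20 | unsymmetrical diisopropylsilaketal | COc1cc(OCc2ccccc2)c(-c2ccc(O[Si](C(C)C)(C(C)C)Oc3ccc(-c4c(OCc5ccccc5)cc(OCc5ccccc5)c5c4C[C@@H](C)N[C@@H]5C)c4cc(C)cc(OC)c34)c3c(OC)cc(C)cc23)c2c1C(C)=N[C@H](C)C2 | intermediate
21 | tri-O-benzyl michellamine F | COc1cc(OCc2ccccc2)c(-c2cc(-c3cc(-c4c(OCc5ccccc5)cc(OCc5ccccc5)c5c4C[C@@H](C)N[C@@H]5C)c4cc(C)cc(OC)c4c3O)c(O)c3c(OC)cc(C)cc23)c2c1C(C)=N[C@H](C)C2 | intermediate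
22 | michellamine F | COc1cc(O)c(-c2cc(-c3cc(-c4c(O)cc(O)c5c4C[C@@H](C)N[C@@H]5C)c4cc(C)cc(OC)c4c3O)c(O)c3c(OC)cc(C)cc23)c2c1C(C)=N[C@H](C)C2 | target

## Totals
Total steps: 18.
Longest linear sequence: 10 steps (Steps 1, 2, 3, 4, 6, 7, 14, 16, 17, 18). The naphthalene branch (Steps 8–13, 14, 16, 17, 18) is also 10.

## Steps most likely to fail
1. **Step 17 (proposed new anodic tethered coupling).** The risks are Si–O loss from the radical cation, over-oxidation, and slow seven-membered-ring closure. Fallback (known chemistry, no tether): Boc-protect 19 and combine it 1:1 with 18. Apply the established Ag2O/Et3N oxidative naphthol coupling to the binaphthylidenediones, then reduce with aqueous Na2S2O4, which leaves C=N intact. Separate the statistical hetero-dimer (at most 50 %) from the two homodimers. The Boc group falls in Step 18.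
2. **Step 6 (with Step 7).** The risks are poor 8-O versus 6-O selectivity in the debenzylation and N- versus O-methylation afterwards. Fallback: buy the regiochemistry. Start from 1-[4-(benzyloxy)-2-hydroxy-6-methoxyphenyl]ethanone and make its aryl triflate. Carry out a Negishi coupling with the organozinc from (R)-N-Boc-1-iodopropan-2-amine (from D-alaninol). TFA then removes Boc and closes the cyclic imine, and NBS bromination at C5 gives 9.
3. **Step 14 (hindered Suzuki coupling on the dihydroisoquinoline bromide).** The risks are Pd binding to the imine, protodeboronation and hydrodebromination. Fallback: build the biaryl before the heterocycle.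
   - Couple the open-chain bromide 5 with 17, keeping the TIPS group.
   - Close the ring by Bischler–Napieralski cyclisation onto the single remaining ortho position.
   - Run the Step 5 chemistry (right half) or the Step 6 and 7 chemistry (left half) on the TIPS-protected biaryl, where the 8-OH is the only free phenol.
   - Remove TIPS with TBAF last.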